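1. Compare noon with spring. Noon's product reads 53.1% at 1.33 min and 52.3% at 3.00 min, with 49.3% of its starting material still there, while spring's climbs higher, to 87.6%. Noon's reagent over starting material is 52.0%, so the two react one to one. For Wednesday's that ratio is 18.8%: this is the ceiling Y, the reagent charge over the starting-material charge, in percent of the starting material charged and taken no higher than 100. Below 100, reagent is the limiting reagent.

| flask | starting material | reagent | free catalyst | remark | time |
|---|---|---|---|---|---|
| dawn | 0.050 M | 0.050 M | 0.030 mM | run made earlier |  |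
| spring | 0.050 M | 0.050 M | 0.079 mM | run made earlier |  |
| midnight | 0.050 M | 0.050 M | 0.16 mM | run made earlier |  |
| noon | 0.050 M | 0.026 M | 0.10 mM | run made earlier |  |
| Thursday's | 0.025 M | 0.0800 M | 0.030 mM |  | 4.0 min |
| Sunday's | 0.20 M | 0.0500 M | 0.050 mM |  | 4.0 min |
| Wednesday's | 0.080 M | 0.0150 M | 0.10 mM |  | 4.0 min |
| Saturday's | 0.080 M | 0.0250 M | 0.20 mM |  | 4.0 min |
| Tuesday's | 0.050 M | 0.0500 M | 0.10 mM |  | 4.0 min |

| run | time / min | product / % | starting material / % |
|---|---|---|---|
| dawn | 0.250 | 8.5 | 92.5 |
| dawn | 0.417 | 12.2 | 86.8 |
| dawn | 0.833 | 22.8 | 76.4 |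
| dawn | 1.33 | 35.9 | 63.4 |
| dawn | 3.00 | 60.3 | 37.5 |
| spring | 0.250 | 19.5 | 82.6 |
| spring | 0.667 | 45.1 | 58.2 |
| spring | 1.33 | 65.5 | 33.2 |
| spring | 2.00 | 79.1 | 19.7 |
| spring | 3.00 | 87.6 | 12.3 |
| midnight | 0.250 | 36.0 | 65.7 |
| midnight | 0.667 | 66.9 | 33.9 |
| midnight | 1.33 | 85.9 | 16.9 |
| midnight | 2.00 | 89.9 | 8.3 |
| midnight | 3.00 | 96.4 | 5.6 |
| noon | 0.250 | 19.2 | 80.8 |
| noon | 0.667 | 41.0 | 57.9 |
| noon | 1.33 | 53.1 | 50.0 |
| noon | 2.00 | 52.1 | 47.2 |
| noon | 3.00 | 52.3 | 49.3 |

(each reading ± 1 percentage point)

- the flasks by amount of product, in percent of the starting material charged, highest first, at 4.0 min (Thursday's / Sunday's / Wednesday's / Saturday's / Tuesday's)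
- the same order at 15 min (Thursday's / Sunday's / Wednesday's / Saturday's / Tuesday's)
- the amount of product, in percent of the starting material charged of the flask you put first, at 4.0 min
- the amount of product, in percent of the starting material charged of the flask you put last, at 4.0 min



2. Objection: a ceiling is useless if the flask doesn't reach it in time. Of the flasks with Y below 100, Sunday's needs the most reagent used per catalyst. Take dawn's average rate up to 1.33 min, scale it by catalyst, and give no credit for Sunday's richer starting material. On that estimate Sunday's reagent lasts about 2.22 min, shorter than 4.0 min.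

3. So I put Saturday's at 31.2%, Sunday's at 25.0% and Wednesday's at 18.8%, at both times asked. Tuesday's ratio is 1.00 and Thursday's 3.20, so Y is 100 for both and does not separate them.

4. First try: count half-lives. Dawn's 37.5% left at 3.00 min reads as a half-life of 2.12 min, and scaling by catalyst gives Tuesday's 6.29 half-lives. Objection: the same count gives midnight 0.535% left at 3.00 min, but the reading is 5.6%. The tail is slower, so I drop the count.

5. Better: match the product E of catalyst and time to a run with equal charges. Tuesday's E equals midnight's at 2.50 min, between readings of 89.9% and 96.4%, so I say 93.1%. Thursday's E equals spring's at 1.52 min, between 65.5% and 79.1%. Objection: Thursday's charges differ from spring's, so this match is rough. But the lower reading stands above Saturday's Y and the higher below my figure for Tuesday's, so I put Thursday's second at 4.0 min.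

6. At 15 min, Thursday's E matches midnight at 2.81 min and Tuesday's at 9.38 min, later than midnight's last reading. Objection: Thursday's excess reagent may lift it, and I cannot compute that away. I keep Tuesday's first, as a thin call.

7. The forecast gives Tuesday's > Thursday's > Saturday's > Sunday's > Wednesday's at 4.0 min and Thursday's > Tuesday's > Saturday's > Sunday's > Wednesday's at 15 min, with 94% and 18.75%, and says “reagent caps the yield in reagent-limited flasks”; at 15 min its first place differs from mine, and its top stands against my 93.1%.

8. The simulation gives Tuesday's > Thursday's > Saturday's > Sunday's > Wednesday's at 4.0 min and Tuesday's > Thursday's > Saturday's > Sunday's > Wednesday's at 15 min, with 94.0% and 18.8%.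

    starting material + free catalyst → catalyst intermediate A (k = 1400 /M/s)
    reagent + catalyst intermediate A → catalyst intermediate B (k = 1100 /M/s)
    catalyst intermediate B ⇌ catalyst intermediate C (K = 8.30, k = 74.0 /s)
    catalyst intermediate C ⇌ free catalyst + product (K = 0.0250 M, k = 18.0 /s)
    2 free catalyst → spent catalyst (k = 2100 /M/s)

At 4.0 min Wednesday's gives 18.8% against its Y of 18.8%, and at 40.0 min it gives 18.8%. Now take the neighbour of Tuesday's charged with 0.12 M of starting material, which is 0.417 equiv of reagent. Its Y is 41.7%, and dawn's scaled rate uses its reagent in 1.11 min. At 4.00 min that neighbour holds 41.7% product, 0% reagent and 58.3% starting material.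

The readings are simulated from invented constants, and the scatter is random.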